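Numbering (germacrane): ten-membered carbocycle C1–C10 with C4 = C(CH3)OH, C5 = CHOH, C6 = CH–O-angelate, C7 = CH carrying the C11 hydroxyisopropyl group, C10 = CH–CH3.
Enabling feature: the C6 carbinol is bonded to C7, and C11–OH is a hydrated isopropenyl group. The unit C6(OH)–C7–C11(=C12) is therefore the homoallylic alcohol left by a [2,3]-Wittig shift of a C6–O–C12 diallyl ether.
Cuts, in order: the ester C–O at C6, the C4–O and C5–O bonds (back to a Z C4=C5 alkene), C11–O (back to isopropenyl), C6–C7 (ring expansion to a 13-membered ether), then O–C12, C3–C4, C7=C11 and C2=C3.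
Forward: (R)-citronellal is methylenated, ozonised, Z-olefinated and joined to a Z-iodobutenyl unit. Williamson closure gives the temporary 13-membered oxacycle, which is contracted to the ten-membered carbocycle.
Stereochemistry: C10 comes from citronellal. C6 and C7 arise together in the contraction (relative: Z C7=C11 alkene; absolute: chiral lithium amide). C4 and C5 come from syn-dihydroxylation of the outer face of the Z ring alkene.

Key step: step 11

Assumption: the route is written for whichever antipode of lithium bis(1-phenylethyl)amide removes the pro-S hydrogen at C6 of the macrocyclic ether. Both antipodes of the amine are commercial, so only the choice between them needs to be settled.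

Step 1
Reactants: 1 but-2-yn-1-ol
Product: 3 (2Z)-3-iodobut-2-en-1-ol, via cyclic alkenylaluminate 2 (not isolated)
Conditions: NaAlH2(OCH2CH2OMe)2, Et2O, 0 °C to rt; then I2, THF, −78 °C to 0 °C
Reagents that add atoms: iodine, II
Why: Hydroxyl-directed trans-hydroalumination of a propargylic alcohol places aluminium on C3 inside the five-membered aluminate 2, so iodinolysis with retention should leave iodine cis to the CH2OH arm (Z).

Step 2
Reactants: 3 (2Z)-3-iodobut-2-en-1-ol
Product: 4 tert-butyl{[(2Z)-3-iodobut-2-en-1-yl]oxy}dimethylsilane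
Conditions: TBSCl, imidazole, CH2Cl2, 0 °C to rt
Reagents that add atoms: tert-butyldimethylsilyl chloride, CC(C)(C)[Si](C)(C)Cl
Why: Routine silyl ether protection of a primary allylic alcohol masks the future C6–OH, so that only the other chain end can later become the chloride.

Step 3
Reactants: 5 (R)-citronellal
Product: 6 (4R)-4,8-dimethylnona-1,7-diene
Conditions: Ph3PCH3Br, KOt-Bu, THF, 0 °C to rt
Reagents that add atoms: methyltriphenylphosphonium bromide, C[P+](c1ccccc1)(c1ccccc1)c1ccccc1.[Br-]
Why: Wittig methylenation of an unhindered aldehyde supplies C3, and the stereocentre (future C10) is β to the carbonyl group and cannot epimerise.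

Step 4
Reactants: 6 (4R)-4,8-dimethylnona-1,7-diene
Product: 8 (4R)-4-methylhept-6-enal, via secondary ozonide 7 (not isolated)
Conditions: O3, CH2Cl2, Sudan Red 7B (trace), −78 °C; then Me2S, −78 °C to rt
Reagents that add atoms: ozone, [O-][O+]=O
Why: In this chemoselective ozonolysis with reductive work-up, electrophilic ozone consumes the trisubstituted isopropylidene alkene well before the monosubstituted vinyl group, and the dye end-point stops the gas flow after the first cleavage.

Step 5
Reactants: 8 (4R)-4-methylhept-6-enal; 9 methyl 2-[bis(2,2,2-trifluoroethoxy)phosphoryl]propanoate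
Product: 11 methyl (2Z,6R)-2,6-dimethylnona-2,8-dienoate, via potassium phosphonate carbanion 10 (not isolated)
Conditions: KN(SiMe3)2, 18-crown-6, THF, −78 °C
Reagents that add atoms: none
Why: In the Still–Gennari variant of the Horner–Wadsworth–Emmons olefination, the electron-poor phosphonate and the dissociated potassium ion make elimination faster than adduct equilibration, which should fix the Z C7=C11 geometry (ester carbon C12 cis to C8).

Step 6
Reactants: 11 methyl (2Z,6R)-2,6-dimethylnona-2,8-dienoate; 4 tert-butyl{[(2Z)-3-iodobut-2-en-1-yl]oxy}dimethylsilane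
Product: 13 methyl (2Z,6S,10Z)-12-[(tert-butyldimethylsilyl)oxy]-2,6,10-trimethyldodeca-2,10-dienoate, via B-alkyl-9-BBN borane 12 (not isolated)
Conditions: 9-BBN, THF, 0 °C to rt; then 4, PdCl2(dppf) (5 mol %), AsPh3, Cs2CO3, DMF–H2O, rt
Reagents that add atoms: none
Why: Bulky 9-BBN hydroborates only the terminal alkene (anti-Markovnikov), and B-alkyl Suzuki–Miyaura coupling on zerovalent palladium joins C3 to C4 with retention at the vinyl iodide, so the Z geometry of 4 becomes the Z C4=C5 alkene while the ester and silyl ether are tolerated.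

Step 7
Reactants: 13 methyl (2Z,6S,10Z)-12-[(tert-butyldimethylsilyl)oxy]-2,6,10-trimethyldodeca-2,10-dienoate
Product: 14 (2Z,6S,10Z)-12-[(tert-butyldimethylsilyl)oxy]-2,6,10-trimethyldodeca-2,10-dien-1-ol
Conditions: i-Bu2AlH, CH2Cl2, −78 °C
Reagents that add atoms: none
Why: 1,2-Reduction of an α,β-unsaturated ester with i-Bu2AlH gives the C12 allylic alcohol without touching the alkene geometry or the silyl ether.

Step 8
Reactants: 14 (2Z,6S,10Z)-12-[(tert-butyldimethylsilyl)oxy]-2,6,10-trimethyldodeca-2,10-dien-1-ol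
Product: 16 tert-butyl{[(2Z,7S,10Z)-12-chloro-3,7,11-trimethyldodeca-2,10-dien-1-yl]oxy}dimethylsilane, via allylic mesylate 15 (not isolated)
Conditions: MsCl, Et3N, CH2Cl2, −40 °C; then LiCl, THF, 0 °C
Reagents that add atoms: lithium chloride, [Li+].[Cl-]
Why: Mesylation followed by SN2 displacement with chloride at low temperature is the standard conversion of a primary allylic alcohol into its chloride without allylic transposition or loss of Z geometry.

Step 9
Reactants: 16 tert-butyl{[(2Z,7S,10Z)-12-chloro-3,7,11-trimethyldodeca-2,10-dien-1-yl]oxy}dimethylsilane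
Product: 17 (2Z,7S,10Z)-12-chloro-3,7,11-trimethyldodeca-2,10-dien-1-ol
Conditions: HF·pyridine, pyridine, THF, 0 °C to rt
Reagents that add atoms: none
Why: Buffered fluoride desilylation frees C6–OH without generating an alkoxide, so the allylic chloride is not attacked prematurely.

Step 10
Reactants: 17 (2Z,7S,10Z)-12-chloro-3,7,11-trimethyldodeca-2,10-dien-1-ol
Product: 19 (3Z,7S,11Z)-3,7,11-trimethyl-1-oxacyclotrideca-3,11-diene, via sodium alkoxide 18 (not isolated)
Conditions: NaH, THF, reflux, syringe-pump addition of 17 (final ca. 2 mM)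
Reagents that add atoms: none
Why: Intramolecular Williamson ether synthesis under pseudo-high dilution closes the 13-membered ring (13-exo-tet) by SN2 attack of the C6 alkoxide on the unhindered primary allylic C12–Cl, and the two Z alkenes bend the chain so that its ends can meet.

Step 11
Reactants: 19 (3Z,7S,11Z)-3,7,11-trimethyl-1-oxacyclotrideca-3,11-diene
Product: 22 (1S,2Z,7S,10S)-3,7-dimethyl-10-(prop-1-en-2-yl)cyclodec-2-en-1-ol, via C6-lithiated ether 20 (not isolated), via lithium alkoxide 21 (not isolated)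
Conditions: chiral [PhCH(CH3)]2NH (the enantiomer that gives the drawn configuration), n-BuLi, THF, 0 °C; add 19, −40 °C to 0 °C; then H2O
Reagents that add atoms: none
Why: The amide removes one C6 hydrogen (reversibly, since the ether is the weaker acid), and the α-oxyallyllithium 20 bonds from C6 to C7 through a five-membered envelope transition state (C6, O, C12, C11, C7) while O–C12 breaks and C11=C12 forms, giving alkoxide 21 irreversibly. This is the ring-contracting [2,3]-Wittig rearrangement, known for nine- and 13-membered cyclic diallyl ethers and, with this type of chiral base, for 13-membered allyl propargyl ethers. The ten-membered carbocycle is closed transannularly, by C6–C7 bonding across the 13-membered ring with O, C12 and C11 leaving the ring (13 to 10), not by an end-to-end cyclisation. The relative configuration follows from the Z C7=C11 alkene: with the C5 vinyl group exo on the envelope, C5 and C8 lie synclinal, as the C5-to-C8 tether also requires, which should give the syn pair, i.e. C6–OH and the C7 isopropenyl group cis on the ring. The absolute sense rests on the base, which should take the pro-S hydrogen at C6, so that C–C bond formation with inversion at the lithiated carbon gives the 1S,10S pair; C10 is too remote to do more than reinforce or erode this, and a minor diastereomer can be removed by chromatography. The step needs C6–H removal rather than C12–H removal or 1,4-elimination: C6H2 adjoins an unsubstituted vinylic CH and is more open to the bulky amide than C12H2 beside the C11 methyl group, a C12 anion formed reversibly would face the more congested shift onto fully substituted C4, and the lithium counter-ion at or below 0 °C should suppress [1,2]-shift and anionic oxy-Cope reaction of 21.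

Step 12
Reactants: 22 (1S,2Z,7S,10S)-3,7-dimethyl-10-(prop-1-en-2-yl)cyclodec-2-en-1-ol
Product: 24 (1S,2Z,7S,10R)-10-(2-hydroxypropan-2-yl)-3,7-dimethylcyclodec-2-en-1-ol, via acetoxymercurial 23 (not isolated)
Conditions: Hg(OAc)2 (1.05 equiv), THF–H2O, 0 °C to rt; then aq NaOH, NaBH4, 0 °C
Reagents that add atoms: water, O
Why: Markovnikov oxymercuration–demercuration takes the unhindered 1,1-disubstituted isopropenyl alkene well ahead of the trisubstituted ring alkene (as in the selective hydration of limonene to α-terpineol), and C11 carries two methyl groups after reduction, so no stereocentre is created.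

Step 13
Reactants: 24 (1S,2Z,7S,10R)-10-(2-hydroxypropan-2-yl)-3,7-dimethylcyclodec-2-en-1-ol; 25 angelic acid
Product: 27 (1S,2Z,7S,10R)-10-(2-hydroxypropan-2-yl)-3,7-dimethylcyclodec-2-en-1-yl (2Z)-2-methylbut-2-enoate, via mixed anhydride 26 (not isolated)
Conditions: 25, 2,4,6-Cl3C6H2COCl, Et3N, toluene, rt; then 24, 75 °C
Reagents that add atoms: none
Why: Yamaguchi-type mixed-anhydride esterification without a nucleophilic catalyst is the established way to transfer an angeloyl group without Z-to-E isomerisation to the tiglate, and only the secondary C6–OH should react because the tertiary C11–OH is too hindered.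

Step 14
Reactants: 27 (1S,2Z,7S,10R)-10-(2-hydroxypropan-2-yl)-3,7-dimethylcyclodec-2-en-1-yl (2Z)-2-methylbut-2-enoate
Product: 29 (1R,2S,3R,7S,10R)-2,3-dihydroxy-10-(2-hydroxypropan-2-yl)-3,7-dimethylcyclodecyl (2Z)-2-methylbut-2-enoate, via cyclic osmate ester 28 (not isolated)
Conditions: OsO4 (5 mol %), NMO, acetone–H2O, 0 °C to rt
Reagents that add atoms: osmium tetroxide, O=[Os](=O)(=O)=O (delivers both oxygen atoms); N-methylmorpholine N-oxide, C[N+]1([O-])CCOCC1; water, O
Why: In this catalytic OsO4/NMO syn-dihydroxylation the electron-rich ring alkene reacts ahead of the conjugated angelate alkene, allylic 1,3-strain with C3H2 holds H6 in the alkene plane so that C7 and the ring chain shield one face, and suprafacial addition to the exposed outer face should set 4R and 5S (4,5-cis, 5-OH trans to the C6 ester).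

Compound list
1 | but-2-yn-1-ol | CC#CCO | starting material
2 | sodium cyclic alkenylaluminate (five-membered ring Al–O–C1–C2=C3, two 2-methoxyethoxy ligands on Al) | [Na+].CC1=CCO[Al-]1(OCCOC)OCCOC | intermediate
3 | (2Z)-3-iodobut-2-en-1-ol | C/C(I)=C/CO | intermediate
4 | tert-butyl{[(2Z)-3-iodobut-2-en-1-yl]oxy}dimethylsilane | C/C(I)=C/CO[Si](C)(C)C(C)(C)C | intermediate
5 | (R)-citronellal, (3R)-3,7-dimethyloct-6-enal | C[C@H](CCC=C(C)C)CC=O | starting material
6 | (4R)-4,8-dimethylnona-1,7-diene | C[C@H](CCC=C(C)C)CC=C | intermediate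
7 | 3,3-dimethyl-5-[(3R)-3-methylhex-5-en-1-yl]-1,2,4-trioxolane (epimers at the ring CH) | C[C@H](CCC1OOC(C)(C)O1)CC=C | intermediate
8 | (4R)-4-methylhept-6-enal | C[C@H](CCC=O)CC=C | intermediate
9 | methyl 2-[bis(2,2,2-trifluoroethoxy)phosphoryl]propanoate | COC(=O)C(C)P(=O)(OCC(F)(F)F)OCC(F)(F)F | starting material
10 | potassium salt of the α-carbanion of 9 | [K+].COC(=O)[C-](C)P(=O)(OCC(F)(F)F)OCC(F)(F)F | intermediate
11 | methyl (2Z,6R)-2,6-dimethylnona-2,8-dienoate | COC(=O)/C(C)=C\CC[C@@H](C)CC=C | intermediate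
12 | methyl (2Z,6S)-9-(9-borabicyclo[3.3.1]nonan-9-yl)-2,6-dimethylnon-2-enoate | COC(=O)/C(C)=C\CC[C@@H](C)CCCB1C2CCCC1CCC2 | intermediate
13 | methyl (2Z,6S,10Z)-12-[(tert-butyldimethylsilyl)oxy]-2,6,10-trimethyldodeca-2,10-dienoate | COC(=O)/C(C)=C\CC[C@@H](C)CCC/C(C)=C\CO[Si](C)(C)C(C)(C)C | intermediate
14 | (2Z,6S,10Z)-12-[(tert-butyldimethylsilyl)oxy]-2,6,10-trimethyldodeca-2,10-dien-1-ol | OC/C(C)=C\CC[C@@H](C)CCC/C(C)=C\CO[Si](C)(C)C(C)(C)C | intermediate
15 | (2Z,6S,10Z)-12-[(tert-butyldimethylsilyl)oxy]-2,6,10-trimethyldodeca-2,10-dien-1-yl methanesulfonate | CS(=O)(=O)OC/C(C)=C\CC[C@@H](C)CCC/C(C)=C\CO[Si](C)(C)C(C)(C)C | intermediate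
16 | tert-butyl{[(2Z,7S,10Z)-12-chloro-3,7,11-trimethyldodeca-2,10-dien-1-yl]oxy}dimethylsilane | ClC/C(C)=C\CC[C@@H](C)CCC/C(C)=C\CO[Si](C)(C)C(C)(C)C | intermediate
17 | (2Z,7S,10Z)-12-chloro-3,7,11-trimethyldodeca-2,10-dien-1-ol | ClC/C(C)=C\CC[C@@H](C)CCC/C(C)=C\CO | intermediate
18 | sodium (2Z,7S,10Z)-12-chloro-3,7,11-trimethyldodeca-2,10-dien-1-olate | [Na+].ClC/C(C)=C\CC[C@@H](C)CCC/C(C)=C\C[O-] | intermediate
19 | (3Z,7S,11Z)-3,7,11-trimethyl-1-oxacyclotrideca-3,11-diene (oxygen bridging C6 and C12) | C1/C(C)=C\CC[C@@H](C)CCC/C(C)=C\CO1 | intermediate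
20 | 19 lithiated at ring position 13 (germacrane C6), drawn as the allyl anion | [Li+].C1/C(C)=C\CC[C@@H](C)CCC/C(C)=C\[CH-]O1 | intermediate
21 | lithium (1S,2Z,7S,10S)-3,7-dimethyl-10-(prop-1-en-2-yl)cyclodec-2-en-1-olate | [Li+].C1C[C@@H](C)CCC/C(C)=C\[C@H]([O-])[C@@H]1C(C)=C | intermediate
22 | (1S,2Z,7S,10S)-3,7-dimethyl-10-(prop-1-en-2-yl)cyclodec-2-en-1-ol | C1C[C@@H](C)CCC/C(C)=C\[C@H](O)[C@@H]1C(C)=C | intermediate
23 | C12-acetoxymercurio C11-carbinol derived from 22 (epimers at C11) | C1C[C@@H](C)CCC/C(C)=C\[C@H](O)[C@@H]1C(C)(O)C[Hg]OC(C)=O | intermediate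
24 | (1S,2Z,7S,10R)-10-(2-hydroxypropan-2-yl)-3,7-dimethylcyclodec-2-en-1-ol | C1C[C@@H](C)CCC/C(C)=C\[C@H](O)[C@@H]1C(C)(C)O | intermediate
25 | angelic acid, (2Z)-2-methylbut-2-enoic acid | C/C=C(/C)C(=O)O | starting material
26 | (2Z)-2-methylbut-2-enoic 2,4,6-trichlorobenzoic anhydride | C/C=C(/C)C(=O)OC(=O)c1c(Cl)cc(Cl)cc1Cl | intermediate
27 | (1S,2Z,7S,10R)-10-(2-hydroxypropan-2-yl)-3,7-dimethylcyclodec-2-en-1-yl (2Z)-2-methylbut-2-enoate | C1C[C@@H](C)CCC/C(C)=C\[C@H](OC(=O)/C(C)=C\C)[C@@H]1C(C)(C)O | intermediate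
28 | cyclic dioxo-osmium diolate of 29 bridging O4 and O5 (hexavalent osmium) | C/C=C(/C)C(=O)O[C@@H]1[C@H](C(C)(C)O)CC[C@@H](C)CCC[C@@](C)(O[Os]2(=O)=O)[C@H]1O2 | intermediate
29 | CNP0130723.1, (1R,2S,3R,7S,10R)-2,3-dihydroxy-10-(2-hydroxypropan-2-yl)-3,7-dimethylcyclodecyl (2Z)-2-methylbut-2-enoate | C/C=C(/C)C(=O)O[C@@H]1[C@H](C(C)(C)O)CC[C@@H](C)CCC[C@@](C)(O)[C@H]1O | target

Total steps: 14. Longest linear sequence: 12 (steps 3 to 14, from 5). Steps 1 and 2 make coupling partner 4.

Steps most likely to fail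

Step 11.
- Risk: Proton removal may occur at C12 or at the allylic ring methylenes C3 and C8, the latter opening the ring by 1,4-elimination. The two faces of the C7=C11 alkene may also be poorly differentiated, because C10 is remote.
- Fallback, from 17 back to 22: the same C6–C7 bond and the same ten-membered ring are made by reductive carbonyl allylation instead of a carbanion rearrangement. MnO2 in CH2Cl2 oxidises the allylic alcohol to (2Z,7S,10Z)-12-chloro-3,7,11-trimethyldodeca-2,10-dienal F1. Slow addition of F1 to CrCl2 in THF is a Nozaki–Hiyama allylation, in which divalent chromium inserts into C12–Cl and the allyl metal adds through C7 to the C6 aldehyde. It should close the ring with the anti preference of allylchromium reagents and give the 6,7-trans epimer (1R,2Z,7S,10S)-3,7-dimethyl-10-(prop-1-en-2-yl)cyclodec-2-en-1-ol F2. Mitsunobu inversion at C6 (4-nitrobenzoic acid, PPh3, DIAD, THF) gives (1S,2Z,7S,10S)-3,7-dimethyl-10-(prop-1-en-2-yl)cyclodec-2-en-1-yl 4-nitrobenzoate F3. K2CO3 in MeOH then releases 22.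

Step 14.
- Risk: The oxidant may reach the wrong alkene face if the ring populates the conformer with the C6 oxygen, rather than H6, in the alkene plane. Slow osmylation may let the angelate alkene react. The ester may migrate from O6 to O5 during work-up.
- Fallback, from 24 back to 29: acylation and oxidation change places, so that the free C6–OH steers the oxidant by hydrogen bonding. Stoichiometric OsO4 with TMEDA in CH2Cl2 at −78 °C should add to the face on which C6–OH lies. This gives the robust (TMEDA)dioxo-osmium 2,3-diolate of (1R,2S,3R,7S,10R)-10-(2-hydroxypropan-2-yl)-3,7-dimethylcyclodecane-1,2,3-triol F4. The chelate itself masks O4 and O5 while C6–OH is acylated with 26 as in step 13, giving the corresponding (TMEDA)dioxo-osmium diolate of 29 F5. Aqueous Na2SO3 in THF then releases 29.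

Step 10.
- Risk: Intermolecular etherification (oligomerisation) may outrun closure of the 13-membered ring, and the alkoxide may cause loss of HCl from the allylic chloride.
- Fallback, from 11 and 3 back to 19: the ether bond is made first between two small pieces, and the macrocycle is closed at C3–C4 by a palladium-catalysed coupling. i-Bu2AlH reduces 11 to (2Z,6R)-2,6-dimethylnona-2,8-dien-1-ol F6. An Appel reaction (CBr4, PPh3) turns 3 into (2Z)-1-bromo-3-iodobut-2-ene F7. NaH in THF joins the two to give (2Z,6R)-1-{[(2Z)-3-iodobut-2-en-1-yl]oxy}-2,6-dimethylnona-2,8-diene F8. 9-BBN hydroborates only the terminal alkene to give the B-alkyl borane 9-[(4S,7Z)-9-{[(2Z)-3-iodobut-2-en-1-yl]oxy}-4,8-dimethylnon-7-en-1-yl]-9-borabicyclo[3.3.1]nonane F9. F9 is added slowly to PdCl2(dppf), AsPh3 and Cs2CO3 in DMF–THF–H2O, an intramolecular B-alkyl Suzuki–Miyaura macrocyclisation, to give 19.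

Further compounds
F1 | step 11 | (2Z,7S,10Z)-12-chloro-3,7,11-trimethyldodeca-2,10-dienal | ClC/C(C)=C\CC[C@@H](C)CCC/C(C)=C\C=O
F2 | step 11 | (1R,2Z,7S,10S)-3,7-dimethyl-10-(prop-1-en-2-yl)cyclodec-2-en-1-ol | C1C[C@@H](C)CCC/C(C)=C\[C@@H](O)[C@@H]1C(C)=C
F3 | step 11 | (1S,2Z,7S,10S)-3,7-dimethyl-10-(prop-1-en-2-yl)cyclodec-2-en-1-yl 4-nitrobenzoate | C1C[C@@H](C)CCC/C(C)=C\[C@H](OC(=O)c2ccc(cc2)[N+](=O)[O-])[C@@H]1C(C)=C
F4 | step 14 | (TMEDA)dioxo-osmium 2,3-diolate of (1R,2S,3R,7S,10R)-10-(2-hydroxypropan-2-yl)-3,7-dimethylcyclodecane-1,2,3-triol | O[C@@H]1[C@H](C(C)(C)O)CC[C@@H](C)CCC[C@@](C)(O[Os-2]23(=O)(=O)[N+](C)(C)CC[N+]2(C)C)[C@H]1O3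
F5 | step 14 | (TMEDA)dioxo-osmium diolate of 29 (O4 and O5 bound to osmium) | C/C=C(/C)C(=O)O[C@@H]1[C@H](C(C)(C)O)CC[C@@H](C)CCC[C@@](C)(O[Os-2]23(=O)(=O)[N+](C)(C)CC[N+]2(C)C)[C@H]1O3
F6 | step 10 | (2Z,6R)-2,6-dimethylnona-2,8-dien-1-ol | OC/C(C)=C\CC[C@@H](C)CC=C
F7 | step 10 | (2Z)-1-bromo-3-iodobut-2-ene | C/C(I)=C/CBr
F8 | step 10 | (2Z,6R)-1-{[(2Z)-3-iodobut-2-en-1-yl]oxy}-2,6-dimethylnona-2,8-diene | C/C(I)=C/COC/C(C)=C\CC[C@@H](C)CC=C
F9 | step 10 | 9-[(4S,7Z)-9-{[(2Z)-3-iodobut-2-en-1-yl]oxy}-4,8-dimethylnon-7-en-1-yl]-9-borabicyclo[3.3.1]nonane | C/C(I)=C/COC/C(C)=C\CC[C@@H](C)CCCB1C2CCCC1CCC2
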